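Substrate cannot sink below 30.0% of its charge in autumn or spring: it goes one for one with partner, the limiting reagent, charged at 1.05 M against 1.5 M.

| flask | substrate | partner | remark | time |
|---|---|---|---|---|
| north-west | 1.5 M | 0.53 M | run made earlier |  |
| north | 1.5 M | 0.79 M | run made earlier |  |
| east | 2.2 M | 1.05 M | run made earlier |  |
| autumn | 1.5 M | 1.05 M |  | 40 h |
| spring | 1.5 M | 1.05 M |  | 120 h |

| run | time / h | adduct / % | target / % | side product / % | substrate / % |
|---|---|---|---|---|---|
| north-west | 2.50 | 2.7 | 3.2 | 0 | 93.5 |
| north-west | 8.00 | 2.2 | 8.5 | 0.1 | 88.4 |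
| north-west | 15.0 | 2.1 | 14.1 | 1.1 | 83.6 |
| north-west | 20.0 | 1.4 | 17.6 | 1.0 | 80.2 |
| north-west | 30.0 | 1.0 | 22.1 | 1.1 | 76.3 |
| north-west | 40.0 | 0.6 | 24.5 | 1.6 | 73.2 |
| north | 3.00 | 4.1 | 5.4 | 0 | 90.0 |
| north | 5.00 | 4.0 | 8.3 | 0.8 | 86.9 |
| north | 8.00 | 3.1 | 12.9 | 0.5 | 83.1 |
| north | 15.0 | 3.0 | 20.2 | 1.1 | 76.4 |
| north | 25.0 | 1.8 | 28.1 | 1.4 | 69.2 |
| north | 40.0 | 1.1 | 35.6 | 2.5 | 61.6 |
| east | 3.00 | 4.9 | 6.3 | 0.5 | 88.3 |
| east | 6.00 | 3.8 | 11.8 | 0.1 | 82.9 |
| east | 12.0 | 2.5 | 19.9 | 1.2 | 75.4 |
| east | 20.0 | 2.0 | 27.0 | 1.9 | 69.2 |
| east | 40.0 | 0.8 | 36.9 | 2.1 | 60.4 |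

(readings scatter by 0.3 percentage points)

- the earlier runs were read with a standard deviation of 0.3 percentage points
- a reading or a percentage of target counts all its forms, free or not

* which of these there is most of at the end, counted by the substrate in it, autumn (substrate / adduct / side product / target)
* which of these there is most of at the end, counted by the substrate in it, spring (substrate / adduct / side product / target)
* how much there is at the end of the one of these that leads, in percent of the substrate charged: autumn
* how much there is at the end of the one of these that leads, in percent of the substrate charged: spring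

So what matters is how fast that floor is approached. Let S and P be free substrate and partner; their difference Δ stays fixed. Adduct reads 1.1% at the last north reading, so we skip it and write the rate as kSP, with k the apparent second-order constant. Then S/P grows from its charged value as exp(kΔt), and near the floor S barely moves, so the rate is pseudo-first-order in P.

That north reading gives k = 0.0289 /M/h; the last east reading, from other charges, gives 0.0275 /M/h. We reckon substrate at 51.4% in autumn and 35.2% in spring. Side product reads 7.02% of target in that north reading, so spring's target comes to 60.6%.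

The forecast, reasoning “Overall this is second-order”, names substrate at 51.5% for autumn and target at 59.5% for spring; our spring target is higher.

The flask gives substrate at 51.4% in autumn and target at 60.9% in spring; that spring target counts crystals, which hold 16.8% of the substrate charged.

    substrate + partner ⇌ adduct (K = 0.0785 /M, k = 0.0110 /M/min)
    adduct → target (k = 0.00634 /min)
    crystals ⇌ target, rate k3*(cs3 - [target]) while solid is left; crystals form when [target] > cs3 (solubility = 0.660 M, k = 0.0671 /min)
    adduct → side product (k = 3.84 × 10⁻⁴ /min)

The difference in time takes substrate down to 35.2% in spring, against 51.4% in autumn, and so below spring's target. Our k leaves 7.43% of spring's partner; the flask holds 7.5%. At ten times the time, substrate stands at 30.0%, on the floor.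

Charged with 2.5 M of substrate, the neighbour of autumn has a floor of 58.0%, and the same k gives 62.9%. The flask gives 63.3%.

The data are simulated for an exercise, and the scatter is random.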